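**Plan**

- Numbering: carbocycle C1 (ketone), C2=C3, C4 (Me), C5 (OH), C6 (O‑methacryloyl), C7, C8 (lactone O), C9, C10 (Me, furanone O bridging to C3); lactone C11(=C13H2)–C12(=O). C6 is a carbinol carbon bonded to C7, C7 lies beta to the lactone carbonyl C12, and C11 carries the exocyclic methylene. The C6–C7 bond is therefore cut as the addition of a C6 ketyl to C7 of a butenolide whose C13 acetoxy group then leaves.
- Further cuts: the C6 ester; C11–C13 (hydroxymethylation) and C7–C8 (aldehyde plus methyl propiolate) of the butenolide; the furanone O–C3 bond (hydroxy ynone cyclisation); C1–C2 (acetylide plus lactone); C4–C5 (crotylboration).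
- Forward: a C2–C6 alkyne (from cis‑2‑butene and silyloxyacetaldehyde) and a C1/C8–C10 lactone (from (R)‑citramalic acid) are joined at C1–C2. The furanone closes first, the butenolide second, the ten‑membered carbocycle third; esterification and desilylation follow.
- Stereochemistry: C10 from (R)‑citramalic acid; C4 and C5 from a reagent‑controlled (Z)‑crotylboration; C8 from a ligand‑controlled alkynylation; C7 and C6 in the samarium ring closure (C7 anti to the C8 side chain, C6 through the ring transition state next to the C5 silyloxy centre).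

Key step: step 17

Assumption: the antipode of each chiral reagent or ligand ((−)‑Ipc2BOMe, ProPhenol, oxazaborolidine) is the one expected to give the configuration drawn; if the sense of induction is opposite, the mirror‑image reagent is used.

Abbreviations: TBS = tert‑butyldimethylsilyl, TMS = trimethylsilyl, Ipc = isopinocampheyl, DMP = Dess–Martin periodinane.

**Step 1**
Reactants: 1 cis‑2‑butene; 2 (tert‑butyldimethylsilyloxy)acetaldehyde
Product: 6 (2S,3R)-1-[(tert-butyldimethylsilyl)oxy]-3-methylpent-4-en-2-ol, via (Z)-crotylpotassium 3 (not isolated), via (Z)-crotyldiisopinocampheylborane 4 (not isolated), via borinate ester 5 (not isolated)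
Conditions: KOt‑Bu, n‑BuLi, THF, −78 to −45 °C; (−)‑Ipc2BOMe, −78 °C; BF3·OEt2; 2, −78 °C; then 3 M NaOH, 30% H2O2, rt
Reagents that add atoms: none
Why: Brown asymmetric crotylboration: the (Z)‑crotylborane adds through a closed chair transition state, so the Z geometry gives the syn methyl/hydroxyl pair and the isopinocampheyl groups choose the aldehyde face, which sets C4 and C5 together.

**Step 2**
Reactants: 6 (2S,3R)-1-[(tert-butyldimethylsilyl)oxy]-3-methylpent-4-en-2-ol
Product: 7 (2S,3R)-1,2-bis[(tert-butyldimethylsilyl)oxy]-3-methylpent-4-ene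
Conditions: TBSCl, imidazole, DMF, rt
Reagents that add atoms: tert‑butyldimethylsilyl chloride, CC(C)(C)[Si](C)(C)Cl
Why: Standard silylation of a secondary alcohol; any earlier 1,2‑silyl shift between O5 and O6 is without consequence because both oxygens end as TBS ethers.

**Step 3**
Reactants: 7 (2S,3R)-1,2-bis[(tert-butyldimethylsilyl)oxy]-3-methylpent-4-ene
Product: 9 (2S,3S)-3,4-bis[(tert-butyldimethylsilyl)oxy]-2-methylbutanal, via secondary ozonide 8 (not isolated)
Conditions: O3, CH2Cl2, −78 °C; then PPh3, −78 °C to rt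
Reagents that add atoms: ozone, [O-][O+]=O
Why: Ozonolysis of the only alkene with reductive work‑up gives the C3 aldehyde under neutral conditions that should leave the alpha centre C4 untouched.

**Step 4**
Reactants: 9 (2S,3S)-3,4-bis[(tert-butyldimethylsilyl)oxy]-2-methylbutanal
Product: 10 (3R,4S)-4,5-bis[(tert-butyldimethylsilyl)oxy]-3-methylpent-1-yne
Conditions: dimethyl (1‑diazo‑2‑oxopropyl)phosphonate, K2CO3, MeOH, 0 °C to rt
Reagents that add atoms: dimethyl (1‑diazo‑2‑oxopropyl)phosphonate (Ohira–Bestmann reagent), CC(=O)C(=[N+]=[N-])P(=O)(OC)OC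
Why: Ohira–Bestmann (Seyferth–Gilbert) homologation turns the aldehyde into the terminal alkyne C2≡C3 under mild carbonate conditions that are routinely used on alpha‑methyl aldehydes without epimerisation.

**Step 5**
Reactants: 11 (R)‑citramalic acid
Product: 12 2-[(4R)-2,2,4-trimethyl-5-oxo-1,3-dioxolan-4-yl]acetic acid
Conditions: 2,2‑dimethoxypropane, TsOH·H2O (cat.), rt
Reagents that add atoms: 2,2‑dimethoxypropane, COC(C)(C)OC
Why: Acid‑catalysed acetal exchange ties the alpha‑hydroxy acid into the five‑membered dioxolanone and leaves the C8 carboxyl free, which differentiates the two acids.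

**Step 6**
Reactants: 12 2-[(4R)-2,2,4-trimethyl-5-oxo-1,3-dioxolan-4-yl]acetic acid
Product: 14 (3R)-3-hydroxy-3-methyloxolan-2-one, via hydroxyethyl dioxolanone 13 (not isolated)
Conditions: BH3·SMe2, THF, 0 °C to rt; MeOH; then TsOH·H2O (cat.), CH2Cl2, rt
Reagents that add atoms: none
Why: Borane reduces the free carboxylic acid chemoselectively beside the dioxolanone, and the primary alcohol then translactonises under acid with loss of acetone; the quaternary centre takes no part.

**Step 7**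
Reactants: 14 (3R)-3-hydroxy-3-methyloxolan-2-one
Product: 15 (3R)-3-methyl-3-[(trimethylsilyl)oxy]oxolan-2-one
Conditions: TMSCl, imidazole, CH2Cl2, 0 °C to rt
Reagents that add atoms: trimethylsilyl chloride, C[Si](C)(C)Cl
Why: Silylation of the tertiary alcohol prevents it from quenching the acetylide in the next step.

**Step 8**
Reactants: 10 (3R,4S)-4,5-bis[(tert-butyldimethylsilyl)oxy]-3-methylpent-1-yne; 15 (3R)-3-methyl-3-[(trimethylsilyl)oxy]oxolan-2-one
Product: 18 (3R,7R,8S)-8,9-bis[(tert-butyldimethylsilyl)oxy]-1-hydroxy-3,7-dimethyl-3-[(trimethylsilyl)oxy]non-5-yn-4-one, via lithium acetylide 16 (not isolated), via lithium lactolate 17 (not isolated)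
Conditions: 10, n‑BuLi, THF, −78 °C; then 15, −78 °C; sat. NH4Cl at −78 °C
Reagents that add atoms: none
Why: Addition of a lithium acetylide to a lactone stops at the tetrahedral lithium lactolate at low temperature and gives the hydroxy ynone on work‑up, which forms C1–C2.

**Step 9**
Reactants: 18 (3R,7R,8S)-8,9-bis[(tert-butyldimethylsilyl)oxy]-1-hydroxy-3,7-dimethyl-3-[(trimethylsilyl)oxy]non-5-yn-4-one
Product: 20 (2R)-5-[(2S,3S)-3,4-bis(tert-butyldimethylsilyloxy)butan-2-yl]-2-(2-hydroxyethyl)-2-methylfuran-3(2H)-one, via dihydroxy ynone 19 (not isolated)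
Conditions: AcOH/THF/H2O (3:1:1), 0 °C to rt; then (4‑CF3C6H4)3PAuCl (5 mol%), AgOTf (5 mol%), toluene, rt
Reagents that add atoms: none
Why: Mild acid removes the labile tertiary TMS ether, and the cationic phosphine–gold catalyst then activates the alkyne for 5‑endo‑dig attack of the C10 hydroxyl on C3 (gold‑catalysed cyclisation of an alpha'‑hydroxy ynone to a 3(2H)‑furanone).

**Step 10**
Reactants: 20 (2R)-5-[(2S,3S)-3,4-bis(tert-butyldimethylsilyloxy)butan-2-yl]-2-(2-hydroxyethyl)-2-methylfuran-3(2H)-one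
Product: 21 2-[(2R)-5-[(2S,3S)-3,4-bis(tert-butyldimethylsilyloxy)butan-2-yl]-2-methyl-3-oxo-2,3-dihydrofuran-2-yl]acetaldehyde
Conditions: DMP, NaHCO3, CH2Cl2, 0 °C to rt
Reagents that add atoms: none
Why: Dess–Martin oxidation gives the C8 aldehyde under buffered, non‑basic conditions that should not trigger beta‑elimination of the furanone oxygen.

**Step 11**
Reactants: 21 2-[(2R)-5-[(2S,3S)-3,4-bis(tert-butyldimethylsilyloxy)butan-2-yl]-2-methyl-3-oxo-2,3-dihydrofuran-2-yl]acetaldehyde; 22 methyl propiolate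
Product: 24 methyl (4S)-5-[(2R)-5-[(2S,3S)-3,4-bis(tert-butyldimethylsilyloxy)butan-2-yl]-2-methyl-3-oxo-2,3-dihydrofuran-2-yl]-4-hydroxypent-2-ynoate, via methylzinc acetylide 23 (not isolated)
Conditions: 22 (3 equiv), Me2Zn (3 equiv), ProPhenol ligand (20 mol%, antipode for the 8S carbinol), Ph3P=O (40 mol%), toluene, 0 to 4 °C; sat. NH4Cl
Reagents that add atoms: none
Why: Catalytic asymmetric alkynylation: the dinuclear zinc–ProPhenol complex delivers the zinc acetylide of methyl propiolate to one aldehyde face, which sets C8 under catalyst control and forms C7–C8.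

**Step 12**
Reactants: 24 methyl (4S)-5-[(2R)-5-[(2S,3S)-3,4-bis(tert-butyldimethylsilyloxy)butan-2-yl]-2-methyl-3-oxo-2,3-dihydrofuran-2-yl]-4-hydroxypent-2-ynoate
Product: 26 (2R)-5-[(2S,3S)-3,4-bis(tert-butyldimethylsilyloxy)butan-2-yl]-2-methyl-2-{[(2S)-5-oxo-2,5-dihydrofuran-2-yl]methyl}furan-3(2H)-one, via (Z)-hydroxy enoate 25 (not isolated)
Conditions: H2 (1 atm), Pd/CaCO3 poisoned with Pb(OAc)2 (Lindlar catalyst), quinoline, EtOAc, rt; then PPTS (cat.), CH2Cl2, rt
Reagents that add atoms: none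
Why: Lindlar semihydrogenation gives the (Z)‑enoate, whose cis geometry brings the C8 hydroxyl to the ester so that lactonisation to the butenolide follows; the poisoned catalyst should not reduce the vinylogous‑ester alkene of the furanone.

**Step 13**
Reactants: 26 (2R)-5-[(2S,3S)-3,4-bis(tert-butyldimethylsilyloxy)butan-2-yl]-2-methyl-2-{[(2S)-5-oxo-2,5-dihydrofuran-2-yl]methyl}furan-3(2H)-one
Product: 27 (2R)-5-[(2S,3S)-3,4-bis(tert-butyldimethylsilyloxy)butan-2-yl]-2-{[(2S)-4-(hydroxymethyl)-5-oxo-2,5-dihydrofuran-2-yl]methyl}-2-methylfuran-3(2H)-one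
Conditions: 37% aq. HCHO, PBu3 (0.3 equiv), THF, rt
Reagents that add atoms: formaldehyde, C=O
Why: Morita–Baylis–Hillman reaction: the phosphine adds reversibly to C7, the enolate is hydroxymethylated at C11 and the phosphine is expelled, as known for cyclic enones and 5‑substituted butenolides; the weakly basic medium should leave C8 alone.

**Step 14**
Reactants: 27 (2R)-5-[(2S,3S)-3,4-bis(tert-butyldimethylsilyloxy)butan-2-yl]-2-{[(2S)-4-(hydroxymethyl)-5-oxo-2,5-dihydrofuran-2-yl]methyl}-2-methylfuran-3(2H)-one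
Product: 28 [(5S)-5-{[(2R)-5-[(2S,3S)-3,4-bis(tert-butyldimethylsilyloxy)butan-2-yl]-2-methyl-3-oxo-2,3-dihydrofuran-2-yl]methyl}-2-oxo-2,5-dihydrofuran-3-yl]methyl acetate
Conditions: Ac2O, pyridine, CH2Cl2, 0 °C
Reagents that add atoms: acetic anhydride, CC(=O)OC(C)=O
Why: Acetylation of the primary allylic alcohol turns the C13 oxygen into the leaving group needed in the ring closure.

**Step 15**
Reactants: 28 [(5S)-5-{[(2R)-5-[(2S,3S)-3,4-bis(tert-butyldimethylsilyloxy)butan-2-yl]-2-methyl-3-oxo-2,3-dihydrofuran-2-yl]methyl}-2-oxo-2,5-dihydrofuran-3-yl]methyl acetate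
Product: 29 [(5S)-5-{[(2R)-5-[(2S,3S)-3-(tert-butyldimethylsilyloxy)-4-hydroxybutan-2-yl]-2-methyl-3-oxo-2,3-dihydrofuran-2-yl]methyl}-2-oxo-2,5-dihydrofuran-3-yl]methyl acetate
Conditions: HF·pyridine, pyridine, THF, 0 °C
Reagents that add atoms: none
Why: Buffered HF·pyridine cleaves the unhindered primary silyl ether at C6 much faster than the secondary one at C5, which sits between two branched carbons.

**Step 16**
Reactants: 29 [(5S)-5-{[(2R)-5-[(2S,3S)-3-(tert-butyldimethylsilyloxy)-4-hydroxybutan-2-yl]-2-methyl-3-oxo-2,3-dihydrofuran-2-yl]methyl}-2-oxo-2,5-dihydrofuran-3-yl]methyl acetate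
Product: 30 [(5S)-5-{[(2R)-5-[(2S,3S)-3-(tert-butyldimethylsilyloxy)-4-oxobutan-2-yl]-2-methyl-3-oxo-2,3-dihydrofuran-2-yl]methyl}-2-oxo-2,5-dihydrofuran-3-yl]methyl acetate
Conditions: DMP, NaHCO3, CH2Cl2, 0 °C; used at once
Reagents that add atoms: none
Why: Dess–Martin oxidation gives the alpha‑silyloxy aldehyde under neutral buffered conditions that should not epimerise C5.

**Step 17**
Reactants: 30 [(5S)-5-{[(2R)-5-[(2S,3S)-3-(tert-butyldimethylsilyloxy)-4-oxobutan-2-yl]-2-methyl-3-oxo-2,3-dihydrofuran-2-yl]methyl}-2-oxo-2,5-dihydrofuran-3-yl]methyl acetate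
Product: 31 (4S,5S,6S,7S,8S,10R)-5-(tert-butyldimethylsilyloxy)-6-hydroxy-1-oxo-3,10-epoxygermacra-2,11(13)-dien-12,8-olide
Conditions: SmI2 (3 equiv, 0.1 M in THF), t‑BuOH (2 equiv), THF, −78 °C, 30 added over 4 h by syringe pump (about 2 mM final); pH 7 phosphate buffer at −78 °C
Reagents that add atoms: none
Why: SmI2 reduces the C6 aldehyde, the most easily reduced carbonyl and activated by its alpha‑silyloxy group, to a samarium ketyl that adds to C7, the beta carbon of the butenolide; the C11 radical then takes a second electron and the trivalent samarium enolate expels the C13 acetate, which leaves the C11=C13 methylene. The closest known reaction type is the SmI2 ketyl–olefin coupling of aldehydes with unsaturated esters and lactones followed by beta‑elimination from the samarium enolate, here applied to a larger ring than the usual five‑ to eight‑membered cases. The ten‑membered carbocycle (nine atoms if counted through the furanone oxygen) closes in exo‑trig mode with C11 outside the new ring, and the two planar five‑membered rings already fix several of its torsions, which should lower the entropic cost. C7 is set by attack on the butenolide face anti to the C9 branch at C8, which gives the trans‑fused lactone, and C6 by the face of the ketyl, which should turn its samarium‑bound oxygen away from the bulky C5 silyloxy group in the ring‑forming transition state. The step needs electron transfer to the aldehyde before the butenolide or the furanone and ring closure before dimerisation or simple reduction: the absence of HMPA, the low temperature and slow addition at high dilution should secure this, and the cold buffered quench protonates the C6 alkoxide before it can attack the lactone.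

**Step 18**
Reactants: 31 (4S,5S,6S,7S,8S,10R)-5-(tert-butyldimethylsilyloxy)-6-hydroxy-1-oxo-3,10-epoxygermacra-2,11(13)-dien-12,8-olide
Product: 32 (4S,5S,6S,7R,8S,10R)-5-(tert-butyldimethylsilyloxy)-6-(methacryloyloxy)-1-oxo-3,10-epoxygermacra-2,11(13)-dien-12,8-olide
Conditions: methacrylic anhydride, Et3N, DMAP (cat.), CH2Cl2, 0 °C to rt
Reagents that add atoms: methacrylic anhydride, C=C(C)C(=O)OC(=O)C(C)=C
Why: DMAP‑catalysed acylation of the secondary C6 alcohol under mildly basic amine conditions that should neither open the lactone nor shift it to O6.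

**Step 19**
Reactants: 32 (4S,5S,6S,7R,8S,10R)-5-(tert-butyldimethylsilyloxy)-6-(methacryloyloxy)-1-oxo-3,10-epoxygermacra-2,11(13)-dien-12,8-olide
Product: 33 (4S,5S,6S,7R,8S,10R)-5-hydroxy-6-(methacryloyloxy)-1-oxo-3,10-epoxygermacra-2,11(13)-dien-12,8-olide
Conditions: HF·pyridine, THF, 0 °C to rt
Reagents that add atoms: none
Why: Acidic fluoride removes the secondary silyl ether without the O6‑to‑O5 acyl shift that a basic fluoride source could cause, and leaves both Michael acceptors untouched.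

**Compound list**

1 | cis‑2‑butene | C/C=C\C | starting material
2 | (tert‑butyldimethylsilyloxy)acetaldehyde | CC(C)(C)[Si](C)(C)OCC=O | starting material
3 | (Z)‑crotylpotassium | C/C=C\C[K] | intermediate
4 | (Z)‑crotyldiisopinocampheylborane (Ipc groups of the (+)‑alpha‑pinene series) | C/C=C\CB([C@@H]1C[C@@H]2C[C@H]([C@H]1C)C2(C)C)[C@@H]1C[C@@H]2C[C@H]([C@H]1C)C2(C)C | intermediate
5 | (2S,3R)-1-[(tert-butyldimethylsilyl)oxy]-3-methylpent-4-en-2-yl diisopinocampheylborinate | CC(C)(C)[Si](C)(C)OC[C@@H](OB([C@@H]1C[C@@H]2C[C@H]([C@H]1C)C2(C)C)[C@@H]1C[C@@H]2C[C@H]([C@H]1C)C2(C)C)[C@H](C)C=C | intermediate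
6 | (2S,3R)-1-[(tert-butyldimethylsilyl)oxy]-3-methylpent-4-en-2-ol | CC(C)(C)[Si](C)(C)OC[C@@H](O)[C@H](C)C=C | intermediate
7 | (2S,3R)-1,2-bis[(tert-butyldimethylsilyl)oxy]-3-methylpent-4-ene | CC(C)(C)[Si](C)(C)OC[C@@H](O[Si](C)(C)C(C)(C)C)[C@H](C)C=C | intermediate
8 | 3-[(2S,3S)-3,4-bis(tert-butyldimethylsilyloxy)butan-2-yl]-1,2,4-trioxolane (secondary ozonide, mixture at the ring carbon) | CC(C)(C)[Si](C)(C)OC[C@@H](O[Si](C)(C)C(C)(C)C)[C@H](C)C1OCOO1 | intermediate
9 | (2S,3S)-3,4-bis[(tert-butyldimethylsilyl)oxy]-2-methylbutanal | CC(C)(C)[Si](C)(C)OC[C@@H](O[Si](C)(C)C(C)(C)C)[C@H](C)C=O | intermediate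
10 | (3R,4S)-4,5-bis[(tert-butyldimethylsilyl)oxy]-3-methylpent-1-yne | CC(C)(C)[Si](C)(C)OC[C@@H](O[Si](C)(C)C(C)(C)C)[C@H](C)C#C | intermediate
11 | (R)‑citramalic acid, (2R)-2-hydroxy-2-methylbutanedioic acid | C[C@@](O)(CC(=O)O)C(=O)O | starting material
12 | 2-[(4R)-2,2,4-trimethyl-5-oxo-1,3-dioxolan-4-yl]acetic acid | C[C@]1(CC(=O)O)OC(C)(C)OC1=O | intermediate
13 | (5R)-5-(2-hydroxyethyl)-2,2,5-trimethyl-1,3-dioxolan-4-one | C[C@]1(CCO)OC(C)(C)OC1=O | intermediate
14 | (3R)-3-hydroxy-3-methyloxolan-2-one | C[C@@]1(O)CCOC1=O | intermediate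
15 | (3R)-3-methyl-3-[(trimethylsilyl)oxy]oxolan-2-one | C[C@@]1(O[Si](C)(C)C)CCOC1=O | intermediate
16 | [(3R,4S)-4,5-bis(tert-butyldimethylsilyloxy)-3-methylpent-1-yn-1-yl]lithium | CC(C)(C)[Si](C)(C)OC[C@@H](O[Si](C)(C)C(C)(C)C)[C@H](C)C#C[Li] | intermediate
17 | lithium lactolate from addition of 16 to 15 (2‑alkynyl‑2‑lithiooxy‑3‑methyl‑3‑(trimethylsilyloxy)oxolane, mixture at the lactol carbon) | CC(C)(C)[Si](C)(C)OC[C@@H](O[Si](C)(C)C(C)(C)C)[C@H](C)C#CC1(O[Li])OCC[C@@]1(C)O[Si](C)(C)C | intermediate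
18 | (3R,7R,8S)-8,9-bis[(tert-butyldimethylsilyl)oxy]-1-hydroxy-3,7-dimethyl-3-[(trimethylsilyl)oxy]non-5-yn-4-one (open form; may equilibrate with its lactol) | CC(C)(C)[Si](C)(C)OC[C@@H](O[Si](C)(C)C(C)(C)C)[C@H](C)C#CC(=O)[C@@](C)(CCO)O[Si](C)(C)C | intermediate
19 | (3R,7R,8S)-8,9-bis[(tert-butyldimethylsilyl)oxy]-1,3-dihydroxy-3,7-dimethylnon-5-yn-4-one | CC(C)(C)[Si](C)(C)OC[C@@H](O[Si](C)(C)C(C)(C)C)[C@H](C)C#CC(=O)[C@@](C)(CCO)O | intermediate
20 | (2R)-5-[(2S,3S)-3,4-bis(tert-butyldimethylsilyloxy)butan-2-yl]-2-(2-hydroxyethyl)-2-methylfuran-3(2H)-one | CC(C)(C)[Si](C)(C)OC[C@@H](O[Si](C)(C)C(C)(C)C)[C@H](C)C1=CC(=O)[C@@](C)(CCO)O1 | intermediate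
21 | 2-[(2R)-5-[(2S,3S)-3,4-bis(tert-butyldimethylsilyloxy)butan-2-yl]-2-methyl-3-oxo-2,3-dihydrofuran-2-yl]acetaldehyde | CC(C)(C)[Si](C)(C)OC[C@@H](O[Si](C)(C)C(C)(C)C)[C@H](C)C1=CC(=O)[C@@](C)(CC=O)O1 | intermediate
22 | methyl propiolate | C#CC(=O)OC | starting material
23 | methyl 3-(methylzincio)prop-2-ynoate | C[Zn]C#CC(=O)OC | intermediate
24 | methyl (4S)-5-[(2R)-5-[(2S,3S)-3,4-bis(tert-butyldimethylsilyloxy)butan-2-yl]-2-methyl-3-oxo-2,3-dihydrofuran-2-yl]-4-hydroxypent-2-ynoate | CC(C)(C)[Si](C)(C)OC[C@@H](O[Si](C)(C)C(C)(C)C)[C@H](C)C1=CC(=O)[C@@](C)(C[C@H](O)C#CC(=O)OC)O1 | intermediate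
25 | methyl (2Z,4S)-5-[(2R)-5-[(2S,3S)-3,4-bis(tert-butyldimethylsilyloxy)butan-2-yl]-2-methyl-3-oxo-2,3-dihydrofuran-2-yl]-4-hydroxypent-2-enoate | CC(C)(C)[Si](C)(C)OC[C@@H](O[Si](C)(C)C(C)(C)C)[C@H](C)C1=CC(=O)[C@@](C)(C[C@H](O)/C=C\C(=O)OC)O1 | intermediate
26 | (2R)-5-[(2S,3S)-3,4-bis(tert-butyldimethylsilyloxy)butan-2-yl]-2-methyl-2-{[(2S)-5-oxo-2,5-dihydrofuran-2-yl]methyl}furan-3(2H)-one | CC(C)(C)[Si](C)(C)OC[C@@H](O[Si](C)(C)C(C)(C)C)[C@H](C)C1=CC(=O)[C@@](C)(C[C@@H]2OC(=O)C=C2)O1 | intermediate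
27 | (2R)-5-[(2S,3S)-3,4-bis(tert-butyldimethylsilyloxy)butan-2-yl]-2-{[(2S)-4-(hydroxymethyl)-5-oxo-2,5-dihydrofuran-2-yl]methyl}-2-methylfuran-3(2H)-one | CC(C)(C)[Si](C)(C)OC[C@@H](O[Si](C)(C)C(C)(C)C)[C@H](C)C1=CC(=O)[C@@](C)(C[C@@H]2OC(=O)C(CO)=C2)O1 | intermediate
28 | [(5S)-5-{[(2R)-5-[(2S,3S)-3,4-bis(tert-butyldimethylsilyloxy)butan-2-yl]-2-methyl-3-oxo-2,3-dihydrofuran-2-yl]methyl}-2-oxo-2,5-dihydrofuran-3-yl]methyl acetate | CC(C)(C)[Si](C)(C)OC[C@@H](O[Si](C)(C)C(C)(C)C)[C@H](C)C1=CC(=O)[C@@](C)(C[C@@H]2OC(=O)C(COC(C)=O)=C2)O1 | intermediate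
29 | [(5S)-5-{[(2R)-5-[(2S,3S)-3-(tert-butyldimethylsilyloxy)-4-hydroxybutan-2-yl]-2-methyl-3-oxo-2,3-dihydrofuran-2-yl]methyl}-2-oxo-2,5-dihydrofuran-3-yl]methyl acetate | OC[C@@H](O[Si](C)(C)C(C)(C)C)[C@H](C)C1=CC(=O)[C@@](C)(C[C@@H]2OC(=O)C(COC(C)=O)=C2)O1 | intermediate
30 | [(5S)-5-{[(2R)-5-[(2S,3S)-3-(tert-butyldimethylsilyloxy)-4-oxobutan-2-yl]-2-methyl-3-oxo-2,3-dihydrofuran-2-yl]methyl}-2-oxo-2,5-dihydrofuran-3-yl]methyl acetate (furanone C6 aldehyde tethered to the 3‑(acetoxymethyl)butenolide) | O=C[C@@H](O[Si](C)(C)C(C)(C)C)[C@H](C)C1=CC(=O)[C@@](C)(C[C@@H]2OC(=O)C(COC(C)=O)=C2)O1 | intermediate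
31 | (4S,5S,6S,7S,8S,10R)-5-(tert-butyldimethylsilyloxy)-6-hydroxy-1-oxo-3,10-epoxygermacra-2,11(13)-dien-12,8-olide (plan numbering; trans‑fused methylene lactone, free C6 hydroxyl; C7 has the same spatial arrangement as in 33 and its descriptor changes only because O6 is not yet acylated) | O[C@@H]1[C@@H](O[Si](C)(C)C(C)(C)C)[C@H](C)C2=CC(=O)[C@@](C)(C[C@@H]3OC(=O)C(=C)[C@@H]13)O2 | intermediate
32 | (4S,5S,6S,7R,8S,10R)-5-(tert-butyldimethylsilyloxy)-6-(methacryloyloxy)-1-oxo-3,10-epoxygermacra-2,11(13)-dien-12,8-olide | C=C(C)C(=O)O[C@@H]1[C@@H](O[Si](C)(C)C(C)(C)C)[C@H](C)C2=CC(=O)[C@@](C)(C[C@@H]3OC(=O)C(=C)[C@@H]13)O2 | intermediate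
33 | CNP0195404.1, (4S,5S,6S,7R,8S,10R)-5-hydroxy-6-(methacryloyloxy)-1-oxo-3,10-epoxygermacra-2,11(13)-dien-12,8-olide | C=C(C)C(=O)O[C@@H]1[C@@H](O)[C@H](C)C2=CC(=O)[C@@](C)(C[C@@H]3OC(=O)C(=C)[C@@H]13)O2 | target

**Step count and risks**

Total step count: 19. Longest linear sequence: 16 steps (steps 1–4, then 8–19).

Step 17 (ring closure). The ketyl may be reduced further or dimerise before it reaches C7, electron transfer may go to the butenolide first, or the ketyl may add through the wrong face at C6. The fallback sets out from 27 and comes back at 31; it closes the same C6–C7 bond by a two‑electron allyl‑metal addition. Appel bromination of 27 (CBr4, PPh3, CH2Cl2, 0 °C) would give the 3‑(bromomethyl)butenolide F1. HF·pyridine would free the primary alcohol F2, and Dess–Martin oxidation would give the bromo aldehyde F3. CrCl2 in THF at high dilution (Nozaki–Hiyama–Kishi‑type allylation) would then form an allylchromium species that adds through its gamma carbon C7 to the C6 aldehyde with shift of the double bond to C11=C13, which should give 31. Additions of 3‑(bromomethyl)butenolides to aldehydes and chromium‑mediated ten‑membered carbocyclisations of this type are known.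

Step 13 (hydroxymethylation). Addition of the phosphine to the substituted beta carbon may be slow, and the basic zwitterion may deprotonate C8, with loss of configuration or elimination of the furanone oxygen. The fallback sets out from 24 and comes back at 27; it replaces nucleophilic catalysis by cross‑coupling. Hydrostannation of the ynoate 24 (Bu3SnH, Pd(PPh3)4 cat., THF; syn addition with tin at the alpha carbon) followed by lactonisation would give the 3‑(tributylstannyl)butenolide F4. Iododestannylation (I2, CH2Cl2, 0 °C) would give the 3‑iodobutenolide F5. Stille coupling with (tributylstannyl)methanol (Pd(PPh3)4, dioxane, 80 °C) would then install the hydroxymethyl group and give 27.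

Step 11 (alkynylation). Facial selectivity may be poor with this functionalised aliphatic aldehyde, and the zinc alkoxide medium may cause beta‑elimination of the furanone oxygen before addition. The fallback sets out from 21 and comes back at 24; it sets C8 by ketone reduction. Lithiated methyl propiolate (LiHMDS, THF, −78 °C) would add quickly to 21 and give the propargylic alcohol as a mixture at C8, F6. Dess–Martin oxidation would give the ynone F7. Corey–Bakshi–Shibata reduction of this alkynyl ketone (oxazaborolidine catalyst, catecholborane, −78 °C) would then set C8 and give 24.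

**Further compounds**

F1 | step 17 | (2R)-5-[(2S,3S)-3,4-bis(tert-butyldimethylsilyloxy)butan-2-yl]-2-{[(2S)-4-(bromomethyl)-5-oxo-2,5-dihydrofuran-2-yl]methyl}-2-methylfuran-3(2H)-one | CC(C)(C)[Si](C)(C)OC[C@@H](O[Si](C)(C)C(C)(C)C)[C@H](C)C1=CC(=O)[C@@](C)(C[C@@H]2OC(=O)C(CBr)=C2)O1
F2 | step 17 | (2R)-2-{[(2S)-4-(bromomethyl)-5-oxo-2,5-dihydrofuran-2-yl]methyl}-5-[(2S,3S)-3-(tert-butyldimethylsilyloxy)-4-hydroxybutan-2-yl]-2-methylfuran-3(2H)-one | OC[C@@H](O[Si](C)(C)C(C)(C)C)[C@H](C)C1=CC(=O)[C@@](C)(C[C@@H]2OC(=O)C(CBr)=C2)O1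
F3 | step 17 | (2S,3S)-3-[(2R)-2-{[(2S)-4-(bromomethyl)-5-oxo-2,5-dihydrofuran-2-yl]methyl}-2-methyl-3-oxo-2,3-dihydrofuran-5-yl]-2-(tert-butyldimethylsilyloxy)butanal | O=C[C@@H](O[Si](C)(C)C(C)(C)C)[C@H](C)C1=CC(=O)[C@@](C)(C[C@@H]2OC(=O)C(CBr)=C2)O1
F4 | step 13 | (2R)-5-[(2S,3S)-3,4-bis(tert-butyldimethylsilyloxy)butan-2-yl]-2-methyl-2-{[(2S)-5-oxo-4-(tributylstannyl)-2,5-dihydrofuran-2-yl]methyl}furan-3(2H)-one | CC(C)(C)[Si](C)(C)OC[C@@H](O[Si](C)(C)C(C)(C)C)[C@H](C)C1=CC(=O)[C@@](C)(C[C@@H]2OC(=O)C([Sn](CCCC)(CCCC)CCCC)=C2)O1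
F5 | step 13 | (2R)-5-[(2S,3S)-3,4-bis(tert-butyldimethylsilyloxy)butan-2-yl]-2-{[(2S)-4-iodo-5-oxo-2,5-dihydrofuran-2-yl]methyl}-2-methylfuran-3(2H)-one | CC(C)(C)[Si](C)(C)OC[C@@H](O[Si](C)(C)C(C)(C)C)[C@H](C)C1=CC(=O)[C@@](C)(C[C@@H]2OC(=O)C(I)=C2)O1
F6 | step 11 | methyl 5-[(2R)-5-[(2S,3S)-3,4-bis(tert-butyldimethylsilyloxy)butan-2-yl]-2-methyl-3-oxo-2,3-dihydrofuran-2-yl]-4-hydroxypent-2-ynoate (mixture at C4) | CC(C)(C)[Si](C)(C)OC[C@@H](O[Si](C)(C)C(C)(C)C)[C@H](C)C1=CC(=O)[C@@](C)(CC(O)C#CC(=O)OC)O1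
F7 | step 11 | methyl 5-[(2R)-5-[(2S,3S)-3,4-bis(tert-butyldimethylsilyloxy)butan-2-yl]-2-methyl-3-oxo-2,3-dihydrofuran-2-yl]-4-oxopent-2-ynoate | CC(C)(C)[Si](C)(C)OC[C@@H](O[Si](C)(C)C(C)(C)C)[C@H](C)C1=CC(=O)[C@@](C)(CC(=O)C#CC(=O)OC)O1
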